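**Strategy.** The cis pair formed by the C3 oxygen and the 1‑formylvinyl branch on C2 of the dihydrofuran ring (O1–C2–C3–C3a–C7a) is treated as an opened α‑methylene‑γ‑butyrolactone fused across C2–C3. That lactone is cut back to an aldehyde, an O‑allenyl group and CO. A ruthenium‑catalysed hetero‑Pauson–Khand cyclocarbonylation of a salicylaldehyde O‑allenyl ether, carrying the (R)‑silyloxyethyl chain para to oxygen, should form C2–C3, Cα–C(=O) and C(=O)–O3 in one operation, close both five‑membered rings and fix C2/C3 as cis. The aldehyde is installed only after the base‑mediated propargyl‑to‑allenyl isomerisation. Afterwards the lactone is reduced, O3 acetylated, the primary carbinol oxidised and the side chain angeloylated.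

Key step: step 6

Remark: nothing in the substrate fixes the absolute sense at C2/C3 in the cyclocarbonylation. The two cis‑fused diastereomers are therefore assumed to form in similar amounts and to be separable by chromatography. Only the (3aS,8bS) isomer is carried on; the (3aR,8bR) isomer is a discarded side product and takes no further part in the route. Atom labels (O1, C2, C3, C3a, C7a, O3, Cα) follow the dihydrobenzofuran numbering of the target.

Abbreviations: TBS = tert‑butyldimethylsilyl, TES = triethylsilyl, TBDPS = tert‑butyldiphenylsilyl.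

**Step 1**
Reactants: 1 1-(4-hydroxy-3-iodophenyl)ethan-1-one; 2 3-bromoprop-1-yne (propargyl bromide)
Product: 3 1-[3-iodo-4-(prop-2-yn-1-yloxy)phenyl]ethan-1-one
Conditions: K2CO3, DMF, rt
Reagents that add atoms: none
Why: Williamson ether synthesis, in which the phenoxide of 1 displaces bromide from the primary propargylic halide by SN2; capping the phenol first keeps the later para‑oxygenated benzylic carbinol from racemising through a quinone methide.

**Step 2**
Reactants: 3 1-[3-iodo-4-(prop-2-yn-1-yloxy)phenyl]ethan-1-one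
Product: 4 (1R)-1-[3-iodo-4-(prop-2-yn-1-yloxy)phenyl]ethan-1-ol
Conditions: RuCl[(R,R)-TsDPEN](p-cymene) (1 mol %), HCO2H/Et3N (5:2), 30 °C
Reagents that add atoms: none
Why: Noyori–Ikariya asymmetric transfer hydrogenation, in which the (R,R)‑configured ruthenium hydride delivers hydride to the Si face of the aryl methyl ketone through the six‑membered outer‑sphere transition state and so sets the (R) carbinol; the aryl iodide and the remote alkyne are not expected to react.

**Step 3**
Reactants: 4 (1R)-1-[3-iodo-4-(prop-2-yn-1-yloxy)phenyl]ethan-1-ol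
Product: 5 tert-butyl{(1R)-1-[3-iodo-4-(prop-2-yn-1-yloxy)phenyl]ethoxy}dimethylsilane
Conditions: TBSCl, imidazole, DMF, rt
Reagents that add atoms: tert-butyldimethylsilyl chloride, CC(C)(C)[Si](C)(C)Cl
Why: Imidazole‑promoted O‑silylation of a secondary alcohol, which leaves the stereocentre untouched and gives an ether that withstands the base, the organomagnesium reagent, hot CO/ruthenium and the hydride used later.

**Step 4**
Reactants: 5 tert-butyl{(1R)-1-[3-iodo-4-(prop-2-yn-1-yloxy)phenyl]ethoxy}dimethylsilane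
Product: 6 tert-butyl{(1R)-1-[3-iodo-4-(propa-1,2-dien-1-yloxy)phenyl]ethoxy}dimethylsilane
Conditions: KOtBu (0.3 equiv), THF, 0 °C → rt
Reagents that add atoms: none
Why: Base‑catalysed propargyl‑to‑allenyl prototropic isomerisation, which should stop at the aryloxyallene under catalytic tert‑butoxide at low temperature; the substrate has no free hydroxyl and no ortho carbonyl group that could add to the allene or trap the intermediate anion.

**Step 5**
Reactants: 6 tert-butyl{(1R)-1-[3-iodo-4-(propa-1,2-dien-1-yloxy)phenyl]ethoxy}dimethylsilane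
Product: 9 5-[(1R)-1-(TBSO)ethyl]-2-(propa-1,2-dien-1-yloxy)benzaldehyde, via arylmagnesium chloride 7 (not isolated), via magnesium hemiaminal alkoxide 8 (not isolated)
Conditions: i-PrMgCl·LiCl, THF, −20 °C; DMF, −20 °C → rt; pH 7 buffer
Reagents that add atoms: N,N-dimethylformamide, CN(C)C=O
Why: Iodine–magnesium exchange followed by Bouveault formylation, run below the temperature at which an arylmagnesium would metalate or add to the allenyl ether; adduct 8 releases the aldehyde on neutral aqueous work‑up, so the acid‑labile allenyl ether never meets acid.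

**Step 6**
Reactants: 9 5-[(1R)-1-(TBSO)ethyl]-2-(propa-1,2-dien-1-yloxy)benzaldehyde; 10 carbon monoxide
Product: 11 (3aS,8bS)-7-[(1R)-1-(TBSO)ethyl]-3-methylidene-3a,8b-dihydrofuro[3,2-b][1]benzofuran-2(3H)-one (cis‑fused α‑methylene lactone across C2–C3; 2S,3S in dihydrobenzofuran numbering)
Conditions: Ru3(CO)12 (5 mol %), CO (20 atm), 1,4-dioxane, 120 °C; silica gel chromatography to remove the (3aR,8bR) cis diastereomer
Reagents that add atoms: none
Why: Proposed new method: zerovalent ruthenium from Ru3(CO)12 should couple the aldehyde C=O and the proximal, oxygen‑bearing C=C of the allenyl ether oxidatively to an oxaruthenacyclopentane (forming C2–C3, with Ru on the central allene carbon), after which CO insertion into the Ru–alkenyl bond and acyl–oxygen reductive elimination form Cα–C(=O) and C(=O)–O3. The closest known reaction type is the Ru3(CO)12‑catalysed hetero‑Pauson–Khand cyclocarbonylation of carbon‑ or nitrogen‑tethered allenyl aldehydes to cis‑fused α‑methylene‑γ‑butyrolactones; an aryloxyallene joined to an aromatic aldehyde has not been used in it. The dihydrofuran ring (O1–C2–C3–C3a–C7a) closes when the metallacycle forms, exo at both the carbonyl and the reacting allene C=C, and the lactone ring closes by reductive elimination from the six‑membered acylruthenium alkoxide. C2 and C3 are created together and must be cis because two fused five‑membered rings cannot be trans‑fused; their absolute sense is not steered by the remote (R) carbinol, so 11 is expected alongside a similar amount of its (3aR,8bR) cis diastereomer, from which it is separated. The step needs the proximal C=C to react, which the three‑atom ortho‑phenylene ether tether should secure as in the carbon‑tethered cases (bonding at the central or distal carbon would mean a six‑ or seven‑membered closure), and the distal CH2 survives as the exocyclic methylene.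

**Step 7**
Reactants: 11 (3aS,8bS)-7-[(1R)-1-(TBSO)ethyl]-3-methylidene-3a,8b-dihydrofuro[3,2-b][1]benzofuran-2(3H)-one
Product: 12 (2S,3S)-5-[(1R)-1-(TBSO)ethyl]-2-(3-hydroxyprop-1-en-2-yl)-2,3-dihydro-1-benzofuran-3-ol
Conditions: (i-Bu)2AlH (4 equiv), CH2Cl2, −78 → 0 °C; aq. KNaC4H4O6
Reagents that add atoms: none
Why: Hydride reduction of the lactone to the diol through the lactol aluminate; (i-Bu)2AlH adds 1,2 only, which avoids the conjugate reduction that would expel the C2 aryloxide and open the dihydrofuran, and C2 and C3 are untouched.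

**Step 8**
Reactants: 12 (2S,3S)-5-[(1R)-1-(TBSO)ethyl]-2-(3-hydroxyprop-1-en-2-yl)-2,3-dihydro-1-benzofuran-3-ol
Product: 14 (2S,3S)-5-[(1R)-1-(TBSO)ethyl]-2-[3-(TBSO)prop-1-en-2-yl]-2,3-dihydro-1-benzofuran-3-yl acetate, via primary silyl ether 13 (not isolated)
Conditions: TBSCl (1.1 equiv), Et3N, DMAP (cat.), CH2Cl2, 0 °C; then Ac2O, Et3N, DMAP, rt
Reagents that add atoms: tert-butyldimethylsilyl chloride, CC(C)(C)[Si](C)(C)Cl; acetic anhydride, CC(=O)OC(C)=O
Why: Sterically controlled silylation followed by DMAP‑catalysed acylation in one flask; TBSCl should react at the primary allylic hydroxyl well before the hindered secondary benzylic C3–OH, which Ac2O then acetylates with retention because only the O–H bond reacts.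

**Step 9**
Reactants: 14 (2S,3S)-5-[(1R)-1-(TBSO)ethyl]-2-[3-(TBSO)prop-1-en-2-yl]-2,3-dihydro-1-benzofuran-3-yl acetate
Product: 15 (2S,3S)-5-[(1R)-1-hydroxyethyl]-2-(3-hydroxyprop-1-en-2-yl)-2,3-dihydro-1-benzofuran-3-yl acetate
Conditions: HF·pyridine, pyridine, THF, 0 °C → rt
Reagents that add atoms: none
Why: Fluoride‑driven cleavage of both silyl ethers; the pyridine‑buffered medium should neither ionise the benzylic acetate or carbinol nor be basic enough to cause acetyl migration.

**Step 10**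
Reactants: 15 (2S,3S)-5-[(1R)-1-hydroxyethyl]-2-(3-hydroxyprop-1-en-2-yl)-2,3-dihydro-1-benzofuran-3-yl acetate
Product: 16 (2S,3S)-5-[(1R)-1-hydroxyethyl]-2-(3-oxoprop-1-en-2-yl)-2,3-dihydro-1-benzofuran-3-yl acetate
Conditions: TEMPO (10 mol %), PhI(OAc)2 (1.1 equiv), CH2Cl2, 0 °C → rt
Reagents that add atoms: none
Why: Oxoammonium‑mediated alcohol oxidation (TEMPO/PhI(OAc)2), which is biased toward unhindered primary alcohols, so the primary allylic hydroxyl should give the enal before the secondary benzylic carbinol reacts; the medium contains no amine or metal that could attack the enal or the acetate.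

**Step 11**
Reactants: 16 (2S,3S)-5-[(1R)-1-hydroxyethyl]-2-(3-oxoprop-1-en-2-yl)-2,3-dihydro-1-benzofuran-3-yl acetate; 17 (2Z)-2-methylbut-2-enoic acid (angelic acid)
Product: 19 (1R)-1-[(2S,3S)-3-(acetyloxy)-2-(3-oxoprop-1-en-2-yl)-2,3-dihydro-1-benzofuran-5-yl]ethyl (2Z)-2-methylbut-2-enoate, via mixed anhydride 18 (not isolated)
Conditions: 17, 2,4,6-Cl3C6H2COCl, Et3N, toluene, rt; then 16, 70 °C
Reagents that add atoms: none
Why: Yamaguchi‑type mixed‑anhydride esterification, in which the benzylic alcohol attacks the unhindered angeloyl carbonyl of 18; leaving out DMAP avoids the reversible conjugate addition that turns angelate into tiglate, and acylation on oxygen retains the (R) configuration.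

**Compound list**

1 | 1-(4-hydroxy-3-iodophenyl)ethan-1-one | CC(=O)c1ccc(O)c(I)c1 | starting material
2 | 3-bromoprop-1-yne (propargyl bromide) | C#CCBr | starting material
3 | 1-[3-iodo-4-(prop-2-yn-1-yloxy)phenyl]ethan-1-one | CC(=O)c1ccc(OCC#C)c(I)c1 | intermediate
4 | (1R)-1-[3-iodo-4-(prop-2-yn-1-yloxy)phenyl]ethan-1-ol | C#CCOc1ccc([C@@H](C)O)cc1I | intermediate
5 | tert-butyl{(1R)-1-[3-iodo-4-(prop-2-yn-1-yloxy)phenyl]ethoxy}dimethylsilane | C#CCOc1ccc([C@@H](C)O[Si](C)(C)C(C)(C)C)cc1I | intermediate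
6 | tert-butyl{(1R)-1-[3-iodo-4-(propa-1,2-dien-1-yloxy)phenyl]ethoxy}dimethylsilane | C=C=COc1ccc([C@@H](C)O[Si](C)(C)C(C)(C)C)cc1I | intermediate
7 | {5-[(1R)-1-(TBSO)ethyl]-2-(propa-1,2-dien-1-yloxy)phenyl}magnesium chloride (LiCl complex) | C=C=COc1ccc([C@@H](C)O[Si](C)(C)C(C)(C)C)cc1[Mg]Cl | intermediate (not isolated)
8 | chloromagnesium alkoxide of {5-[(1R)-1-(TBSO)ethyl]-2-(propa-1,2-dien-1-yloxy)phenyl}(dimethylamino)methanol, either configuration at the new carbon | C=C=COc1ccc([C@@H](C)O[Si](C)(C)C(C)(C)C)cc1C(O[Mg]Cl)N(C)C | intermediate (not isolated)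
9 | 5-[(1R)-1-(TBSO)ethyl]-2-(propa-1,2-dien-1-yloxy)benzaldehyde | C=C=COc1ccc([C@@H](C)O[Si](C)(C)C(C)(C)C)cc1C=O | intermediate
10 | carbon monoxide | [C-]#[O+] | starting material
11 | (3aS,8bS)-7-[(1R)-1-(TBSO)ethyl]-3-methylidene-3a,8b-dihydrofuro[3,2-b][1]benzofuran-2(3H)-one | C=C3[C@@H]1Oc2ccc([C@@H](C)O[Si](C)(C)C(C)(C)C)cc2[C@@H]1OC3=O | intermediate
12 | (2S,3S)-5-[(1R)-1-(TBSO)ethyl]-2-(3-hydroxyprop-1-en-2-yl)-2,3-dihydro-1-benzofuran-3-ol | C=C(CO)[C@@H]1Oc2ccc([C@@H](C)O[Si](C)(C)C(C)(C)C)cc2[C@@H]1O | intermediate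
13 | (2S,3S)-5-[(1R)-1-(TBSO)ethyl]-2-[3-(TBSO)prop-1-en-2-yl]-2,3-dihydro-1-benzofuran-3-ol | C=C(CO[Si](C)(C)C(C)(C)C)[C@@H]1Oc2ccc([C@@H](C)O[Si](C)(C)C(C)(C)C)cc2[C@@H]1O | intermediate (not isolated)
14 | (2S,3S)-5-[(1R)-1-(TBSO)ethyl]-2-[3-(TBSO)prop-1-en-2-yl]-2,3-dihydro-1-benzofuran-3-yl acetate | C=C(CO[Si](C)(C)C(C)(C)C)[C@@H]1Oc2ccc([C@@H](C)O[Si](C)(C)C(C)(C)C)cc2[C@@H]1OC(C)=O | intermediate
15 | (2S,3S)-5-[(1R)-1-hydroxyethyl]-2-(3-hydroxyprop-1-en-2-yl)-2,3-dihydro-1-benzofuran-3-yl acetate | C=C(CO)[C@@H]1Oc2ccc([C@@H](C)O)cc2[C@@H]1OC(C)=O | intermediate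
16 | (2S,3S)-5-[(1R)-1-hydroxyethyl]-2-(3-oxoprop-1-en-2-yl)-2,3-dihydro-1-benzofuran-3-yl acetate | C=C(C=O)[C@@H]1Oc2ccc([C@@H](C)O)cc2[C@@H]1OC(C)=O | intermediate
17 | (2Z)-2-methylbut-2-enoic acid (angelic acid) | C/C=C(/C)C(=O)O | starting material
18 | (2Z)-2-methylbut-2-enoic 2,4,6-trichlorobenzoic anhydride | C/C=C(/C)C(=O)OC(=O)c1c(Cl)cc(Cl)cc1Cl | intermediate (not isolated)
19 | (1R)-1-[(2S,3S)-3-(acetyloxy)-2-(3-oxoprop-1-en-2-yl)-2,3-dihydro-1-benzofuran-5-yl]ethyl (2Z)-2-methylbut-2-enoate | C=C(C=O)[C@@H]1Oc2ccc([C@@H](C)OC(=O)/C(C)=C\C)cc2[C@@H]1OC(C)=O | target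

**Count.** Total steps: 11. Longest linear sequence: 11 steps (1 → 19).

**Steps most likely to fail**

Step 6 (proposed new method). The aldehyde C–H bond may add across the allene or lose CO instead of entering the metallacycle. The electron‑rich aryloxyallene may oligomerise at 120 °C, or the oxidative coupling may not engage the enol‑ether‑like C=C. Facial selectivity is absent in any case, which halves the usable material. The fallback uses known chemistry, makes C2–C3 by allyl transfer and adds the carbonyl afterwards. It sets out from 9. Palladium‑catalysed silastannylation of the allene with Me3SiSnBu3 ([(C3H5)PdCl]2, THF, rt) places silicon on the central carbon and generates a γ‑aryloxyallylstannane, which adds to the ortho aldehyde through a cyclic transition state. After aqueous work‑up this should give the cis alcohol (2R,3S)-5-[(1R)-1-(TBSO)ethyl]-2-[1-(trimethylsilyl)ethenyl]-2,3-dihydro-1-benzofuran-3-ol F1; the C2 descriptor changes only because silicon raises the priority of the vinyl branch, and the geometry is that of 11. It is separated from its cis diastereomer (2S,3R)-5-[(1R)-1-(TBSO)ethyl]-2-[1-(trimethylsilyl)ethenyl]-2,3-dihydro-1-benzofuran-3-ol F2. Iododesilylation with N‑iodosuccinimide (MeCN, 0 °C) should give the vinyl iodide (2R,3S)-5-[(1R)-1-(TBSO)ethyl]-2-(1-iodoethenyl)-2,3-dihydro-1-benzofuran-3-ol F3. Carbonylative lactonisation (Pd(PPh3)4, CO 1 atm, Et3N, MeCN, 60 °C), in which zerovalent palladium inserts into C–I, takes up CO and is intercepted by the C3 hydroxyl, comes back to the route at 11.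

Step 11. The angeloyl group may isomerise to tigloyl during acylation. The α‑substituted acrolein may also suffer conjugate addition, followed by loss of the C2 aryloxide or of acetic acid, under warm basic conditions. The fallback installs the angelate before the enal exists and makes a neutral oxidation the last step. It sets out from 12. Primary‑selective silylation (TBDPSCl, imidazole, CH2Cl2, 0 °C) gives (2S,3S)-5-[(1R)-1-(TBSO)ethyl]-2-[3-(TBDPSO)prop-1-en-2-yl]-2,3-dihydro-1-benzofuran-3-ol F4, which is acetylated in the same flask (Ac2O, DMAP) to the corresponding 3-yl acetate F5. AcOH/THF/H2O at rt cleaves the side‑chain TBS ether and leaves the far more acid‑stable primary TBDPS ether, giving (2S,3S)-5-[(1R)-1-hydroxyethyl]-2-[3-(TBDPSO)prop-1-en-2-yl]-2,3-dihydro-1-benzofuran-3-yl acetate F6. Acylation with anhydride 18 as in step 11 gives (1R)-1-{(2S,3S)-3-(acetyloxy)-2-[3-(TBDPSO)prop-1-en-2-yl]-2,3-dihydro-1-benzofuran-5-yl}ethyl (2Z)-2-methylbut-2-enoate F7. HF·pyridine/pyridine (THF, rt) frees the allylic alcohol (1R)-1-[(2S,3S)-3-(acetyloxy)-2-(3-hydroxyprop-1-en-2-yl)-2,3-dihydro-1-benzofuran-5-yl]ethyl (2Z)-2-methylbut-2-enoate F8. MnO2 (CH2Cl2, rt) then oxidises it, arriving at 19.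

Step 10. Chemoselectivity may be lost through competing oxidation of the activated secondary benzylic carbinol. The fallback keeps that carbinol silylated during the oxidation by using two silyl groups of different lability. It sets out from 12. TESCl (imidazole, CH2Cl2, −78 °C) gives (2S,3S)-5-[(1R)-1-(TBSO)ethyl]-2-[3-(TESO)prop-1-en-2-yl]-2,3-dihydro-1-benzofuran-3-ol F9, acetylated in the same flask (Ac2O, DMAP) to the corresponding 3-yl acetate F10. Brief treatment with HF·pyridine/pyridine (THF, 0 °C) removes only the primary TES ether, giving (2S,3S)-5-[(1R)-1-(TBSO)ethyl]-2-(3-hydroxyprop-1-en-2-yl)-2,3-dihydro-1-benzofuran-3-yl acetate F11. MnO2 (CH2Cl2, rt) oxidises the only free, allylic hydroxyl to (2S,3S)-5-[(1R)-1-(TBSO)ethyl]-2-(3-oxoprop-1-en-2-yl)-2,3-dihydro-1-benzofuran-3-yl acetate F12. HF·pyridine (THF, rt) then removes the side‑chain TBS ether, coming back to the route at 16.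

**Further compounds**

F1 | step 6 | (2R,3S)-5-[(1R)-1-(TBSO)ethyl]-2-[1-(trimethylsilyl)ethenyl]-2,3-dihydro-1-benzofuran-3-ol | C=C([Si](C)(C)C)[C@@H]1Oc2ccc([C@@H](C)O[Si](C)(C)C(C)(C)C)cc2[C@@H]1O
F2 | step 6 | (2S,3R)-5-[(1R)-1-(TBSO)ethyl]-2-[1-(trimethylsilyl)ethenyl]-2,3-dihydro-1-benzofuran-3-ol | C=C([Si](C)(C)C)[C@H]1Oc2ccc([C@@H](C)O[Si](C)(C)C(C)(C)C)cc2[C@H]1O
F3 | step 6 | (2R,3S)-5-[(1R)-1-(TBSO)ethyl]-2-(1-iodoethenyl)-2,3-dihydro-1-benzofuran-3-ol | C=C(I)[C@@H]1Oc2ccc([C@@H](C)O[Si](C)(C)C(C)(C)C)cc2[C@@H]1O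
F4 | step 11 | (2S,3S)-5-[(1R)-1-(TBSO)ethyl]-2-[3-(TBDPSO)prop-1-en-2-yl]-2,3-dihydro-1-benzofuran-3-ol | C=C(CO[Si](c3ccccc3)(c3ccccc3)C(C)(C)C)[C@@H]1Oc2ccc([C@@H](C)O[Si](C)(C)C(C)(C)C)cc2[C@@H]1O
F5 | step 11 | (2S,3S)-5-[(1R)-1-(TBSO)ethyl]-2-[3-(TBDPSO)prop-1-en-2-yl]-2,3-dihydro-1-benzofuran-3-yl acetate | C=C(CO[Si](c3ccccc3)(c3ccccc3)C(C)(C)C)[C@@H]1Oc2ccc([C@@H](C)O[Si](C)(C)C(C)(C)C)cc2[C@@H]1OC(C)=O
F6 | step 11 | (2S,3S)-5-[(1R)-1-hydroxyethyl]-2-[3-(TBDPSO)prop-1-en-2-yl]-2,3-dihydro-1-benzofuran-3-yl acetate | C=C(CO[Si](c3ccccc3)(c3ccccc3)C(C)(C)C)[C@@H]1Oc2ccc([C@@H](C)O)cc2[C@@H]1OC(C)=O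
F7 | step 11 | (1R)-1-{(2S,3S)-3-(acetyloxy)-2-[3-(TBDPSO)prop-1-en-2-yl]-2,3-dihydro-1-benzofuran-5-yl}ethyl (2Z)-2-methylbut-2-enoate | C=C(CO[Si](c3ccccc3)(c3ccccc3)C(C)(C)C)[C@@H]1Oc2ccc([C@@H](C)OC(=O)/C(C)=C\C)cc2[C@@H]1OC(C)=O
F8 | step 11 | (1R)-1-[(2S,3S)-3-(acetyloxy)-2-(3-hydroxyprop-1-en-2-yl)-2,3-dihydro-1-benzofuran-5-yl]ethyl (2Z)-2-methylbut-2-enoate | C=C(CO)[C@@H]1Oc2ccc([C@@H](C)OC(=O)/C(C)=C\C)cc2[C@@H]1OC(C)=O
F9 | step 10 | (2S,3S)-5-[(1R)-1-(TBSO)ethyl]-2-[3-(TESO)prop-1-en-2-yl]-2,3-dihydro-1-benzofuran-3-ol | C=C(CO[Si](CC)(CC)CC)[C@@H]1Oc2ccc([C@@H](C)O[Si](C)(C)C(C)(C)C)cc2[C@@H]1O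
F10 | step 10 | (2S,3S)-5-[(1R)-1-(TBSO)ethyl]-2-[3-(TESO)prop-1-en-2-yl]-2,3-dihydro-1-benzofuran-3-yl acetate | C=C(CO[Si](CC)(CC)CC)[C@@H]1Oc2ccc([C@@H](C)O[Si](C)(C)C(C)(C)C)cc2[C@@H]1OC(C)=O
F11 | step 10 | (2S,3S)-5-[(1R)-1-(TBSO)ethyl]-2-(3-hydroxyprop-1-en-2-yl)-2,3-dihydro-1-benzofuran-3-yl acetate | C=C(CO)[C@@H]1Oc2ccc([C@@H](C)O[Si](C)(C)C(C)(C)C)cc2[C@@H]1OC(C)=O
F12 | step 10 | (2S,3S)-5-[(1R)-1-(TBSO)ethyl]-2-(3-oxoprop-1-en-2-yl)-2,3-dihydro-1-benzofuran-3-yl acetate | C=C(C=O)[C@@H]1Oc2ccc([C@@H](C)O[Si](C)(C)C(C)(C)C)cc2[C@@H]1OC(C)=O
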